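- theta: starting material 0.40 M; gas phase 200 mM (held); free catalyst 4 mM; run made earlier
- flask: starting material 0.80 M; gas phase 200 mM (held); free catalyst 4.0 mM; time 8.0 min

- theta (time / s: target / %, starting material / %): 10.0: 1.4, 100.0; 12.0: 1.5, 98.9; 20.0: 2.2, 97.8; 40.0: 5.9, 94.1; 60.0: 9.8, 89.2; 90.0: 16.2, 84.2

(scatter of a reading: 0.5 percentage points)

- at the start none of the gas phase is in solution

- green: doubling the amount of free catalyst, all else as stated
- violet: doubling the transfer coefficient of the gas phase, all else as stated
- blue: doubling the saturation concentration of gas phase, all else as stated

- how much target there is at 8.0 min, in percent of the starting material charged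
- concentration of dissolved gas in solution at 50 s, in percent of saturation
- the change that raises the amount of target at 8.0 min, in percent of the starting material charged most ("none" if none brings more than 2 percentage points) (green / violet / blue / none)
- amount of target at 8.0 min, in percent of the starting material charged, after green

Slowness comes first in the theta run, so read it with one quantity: the turnover count, the target formed per free catalyst charged. By 90.0 s it reads 16.2.

Now draw the curve. From 10.0 s to 20.0 s the count climbs at 0.0800 /s, but from 40.0 s to 90.0 s it climbs at 0.206 /s, faster, and these are readings with their scatter. So the readings show a knee: the straight part, drawn back, meets zero at about 11.4 s.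

In the flask, the count has a ceiling of 200, twice that of the theta run. Hold the same speed per catalyst, and the line stands at 96.5 after 8.0 min, below the ceiling; that line means 48.2% target. But it asks each catalyst for 5.96 times the last count read, and the readings show no level. My own reckoning is therefore a bracket, not a point: from 8.10%, the count already seen, up to that line.

The forecast stands above my line: target 51% (46% to 56%), dissolved gas at 50 s 5.3% of saturation (3% to 10%), blue as the best change, and target 53% after green (48% to 60%), on a slope “that does not fall as starting material is used”.

The flask gives 14.6% of target, a count of 29.1, inside my bracket at about a third of the line. In the flask, dissolved gas at 50 s is 51.5% of saturation, blue gains most with 15 percentage points, and green gives 25.5% of target.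

    gas phase ⇌ dissolved gas, rate k1*(csat - [dissolved gas]) (kL = 0.0217 /s)
    starting material + dissolved gas + free catalyst → free catalyst + target (k = 8.36 /M²/s)
    target → over-reaction product (k = 5.15 × 10⁻⁶ /s)
    starting material + free catalyst → spent catalyst (k = 0.0250 /M/s)

At 8.00 min this flask holds free catalyst at 0.0226% of its charge and spent catalyst at >99.9%, while 85% of the starting material is still there. The neighbour flask charged with 0.48 M of starting material reaches a count of 37.0 at the same time, higher than this flask, with 1.21% of its free catalyst left. Left until 80.0 min, this flask holds no more target: it goes from 14.6% to 14.3%, a loss of 0.30 points, and over-reaction product reaches 0.351%.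

The data stem from a simulated flask for an exercise, noise included.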